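Numbering: cyclopenta[c]pyran locants of the target are used throughout (ring oxygen O2; C2' is the acetoxy carbon of the side chain).
Cuts: C1–C3(coumarin), C3–C1'(acyl chain), and inside the pyran ring O2–C3 and C4–C4a.
Enabling feature: O2–C1–C7a–C4a is the O=C–C=C unit of a cyclopentene carbaldehyde and C3–C4 with its methyl is a propionate at the ester level, so the dihydropyran is the [4+2] adduct of that enal with a propionate ketene acetal (C3 as ortho ester).
Forward: cyclopentene by ring-closing metathesis of α-methylenated (S)-citronellal; pyran ring by the chromium-catalysed hetero-Diels–Alder step; ortho ester unmasked and re-closed as a 1-methoxy lactone; acyl chain joined at C3 through the ketene acetal triflate and a chromium/nickel coupling; coumarin joined last at C1 through the ring oxocarbenium ion.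
Stereochemistry: C7 from (S)-citronellal; C4a from the catalyst, backed by the C7 methyl; C7a by protonation on the face away from the C4a branch; C1 by attack on the convex face of the cis-fused oxocarbenium ion; C2' from (R)-2-hydroxy-3-methylbutanoic acid.

Key step: step 4

Assumption: the CrCl(L) complex built from (1R,2S)-1-aminoindan-2-ol is taken as the enantiomer that sends the ketene acetal to the face of C4a anti to the C7 methyl; if the pairing is the reverse, the mirror-image complex takes its place.
Note on descriptors: the descriptor at C4a reads R in compounds 6, 7 and F2 and S elsewhere only because the priorities of its neighbours change; the centre itself is not touched after step 4.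

Step 1
Reactants: 1 (S)-citronellal
Product: 2 (3S)-3,7-dimethyl-2-methylideneoct-6-enal
Conditions: 37% aq. CH2O, pyrrolidine (10 mol %), EtCO2H (10 mol %), i-PrOH, 45 °C
Reagents that add atoms: formaldehyde, C=O
Why: Amine-catalysed Mannich condensation with formaldehyde followed by loss of the amine (α-methylenation) should give the 2-methylidene aldehyde; the C3 centre is not enolisable and is kept.

Step 2
Reactants: 2 (3S)-3,7-dimethyl-2-methylideneoct-6-enal
Product: 3 (5S)-5-methylcyclopent-1-ene-1-carbaldehyde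
Conditions: second-generation Grubbs catalyst (H2IMes)(PCy3)Cl2Ru=CHPh (2 mol %), CH2Cl2, 40 °C
Reagents that add atoms: none
Why: Ring-closing metathesis between the 1,1-disubstituted and the trisubstituted alkene closes the five-membered ring with loss of 2-methylpropene; no stereocentre is formed or touched.

Step 3
Reactants: 4 triethyl orthopropionate
Product: 5 1,1-diethoxyprop-1-ene
Conditions: Al(OtBu)3 (cat.), neat, 180 °C, EtOH distilled off; then fractional distillation
Reagents that add atoms: none
Why: Thermal dealcoholation of an ortho ester with an aluminium alkoxide (1,2-elimination of ethanol) is the classical way to a ketene acetal; no stereocentre.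

Step 4
Reactants: 3 (5S)-5-methylcyclopent-1-ene-1-carbaldehyde; 5 1,1-diethoxyprop-1-ene
Product: 6 (4aR,7S)-3,3-diethoxy-4,7-dimethyl-3,4,4a,5,6,7-hexahydrocyclopenta[c]pyran (epimers at C4)
Conditions: CrCl(L) (5 mol %; L = Schiff-base dianion of (1R,2S)-1-aminoindan-2-ol and 3-(1-adamantyl)-2-hydroxy-5-methylbenzaldehyde), 5 (2 equiv), 4 Å MS, t-BuOMe, −20 → 0 °C; filtration through basic Al2O3
Reagents that add atoms: none
Why: Proposed new method: the chromium Schiff-base chloride complexes are proven for enol ethers with cyclopentene carbaldehydes but not yet with a ketene acetal as the 2π partner; coordination of the aldehyde oxygen of 3 to trivalent chromium lowers the LUMO of the s-cis O=C1–C7a=C4a oxadiene, the nucleophilic C4 of 5 bonds to C4a and the aldehyde oxygen to the acetal carbon C3 in a concerted, asynchronous [4+2] addition (a Michael-type zwitterion closing at oxygen would give the same adduct). The closest known reactions are the inverse-demand hetero-Diels–Alder additions of ethyl vinyl ether to 5-substituted cyclopent-1-ene carbaldehydes under this catalyst class and the uncatalysed cycloadditions of ketene acetals to enals. The dihydropyran ring closes in the [4+2] mode, both new bonds forming on one face of the ketene acetal. C4a is set by the catalyst, which delivers 5 to the face anti to the C7 methyl, the face the substrate itself weakly favours, while C4 depends only on endo or exo approach and is erased in step 12. The step needs 1,4- rather than 1,2-addition and one face of C4a: the matching polarity of enal and ketene acetal secures the first, and the low temperature, which holds back the uncatalysed reaction, leaves the second to the catalyst.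

Step 5
Reactants: 6 (4aR,7S)-3,3-diethoxy-4,7-dimethyl-3,4,4a,5,6,7-hexahydrocyclopenta[c]pyran
Product: 8 ethyl 2-[(1S,2R,3S)-2-formyl-3-methylcyclopentyl]propanoate (epimers at the ester α-carbon), via enol ester 7 (not isolated)
Conditions: AcOH, THF/H2O, 0 °C; NaHCO3 quench; crude product used at once
Reagents that add atoms: water, O
Why: Ortho ester hydrolysis expels the enol, the best leaving group, and the enol is protonated at C7a on the face away from the bulky C4a branch (kinetic ketonisation), which should place the formyl group cis to that branch and trans to the C7 methyl.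

Step 6
Reactants: 8 ethyl 2-[(1S,2R,3S)-2-formyl-3-methylcyclopentyl]propanoate
Product: 9 ethyl 2-[(1S,2R,3S)-2-(dimethoxymethyl)-3-methylcyclopentyl]propanoate
Conditions: HC(OMe)3, PPTS (cat.), MeOH, 0 °C → rt
Reagents that add atoms: trimethyl orthoformate, COC(OC)OC; methanol, CO
Why: Acid-catalysed acetalisation driven by the orthoformate masks the aldehyde and freezes the C7a centre, which can no longer enolise.

Step 7
Reactants: 9 ethyl 2-[(1S,2R,3S)-2-(dimethoxymethyl)-3-methylcyclopentyl]propanoate
Product: 11 2-[(1S,2R,3S)-2-(dimethoxymethyl)-3-methylcyclopentyl]propanoic acid, via lithium carboxylate 10 (not isolated)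
Conditions: LiOH·H2O, THF/MeOH/H2O, 40 °C; then 1 M HCl to pH 4, 0 °C
Reagents that add atoms: lithium hydroxide, [Li+].[OH-]
Why: Saponification of the ethyl ester leaves the acetal untouched; the only enolisable centre, the acid α-carbon, becomes sp2 in step 12.

Step 8
Reactants: 11 2-[(1S,2R,3S)-2-(dimethoxymethyl)-3-methylcyclopentyl]propanoic acid
Product: 12 (4aS,7S,7aR)-1-methoxy-4,7-dimethylhexahydrocyclopenta[c]pyran-3(1H)-one (epimers at C1 and C4)
Conditions: CSA (5 mol %), 5 Å MS, CH2Cl2, rt
Reagents that add atoms: none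
Why: Acid ionises the dimethyl acetal and the cis carboxylic acid traps the oxocarbenium ion as the six-membered alkoxy lactone (pseudo ester formation), re-forming the O2–C3 bond; C1 is a mixed acetal whose configuration is erased in step 18.

Step 9
Reactants: 13 (R)-2-hydroxy-3-methylbutanoic acid
Product: 14 methyl (2R)-2-hydroxy-3-methylbutanoate
Conditions: MeOH, H2SO4 (cat.), reflux
Reagents that add atoms: methanol, CO
Why: Fischer esterification; the α-hydroxy centre is not affected.

Step 10
Reactants: 14 methyl (2R)-2-hydroxy-3-methylbutanoate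
Product: 15 methyl (2R)-2-[(tert-butyldimethylsilyl)oxy]-3-methylbutanoate
Conditions: t-BuMe2SiCl, imidazole, DMF, rt
Reagents that add atoms: tert-butyldimethylsilyl chloride, CC(C)(C)[Si](C)(C)Cl
Why: Standard O-silylation; a silyl ether is preferred to the acetate because it cannot migrate to the neighbouring hydroxyl formed in step 13.

Step 11
Reactants: 15 methyl (2R)-2-[(tert-butyldimethylsilyl)oxy]-3-methylbutanoate
Product: 17 (2R)-2-[(tert-butyldimethylsilyl)oxy]-3-methylbutanal, via aluminium hemiacetal 16 (not isolated)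
Conditions: i-Bu2AlH, CH2Cl2, −78 °C; then aq. potassium sodium tartrate
Reagents that add atoms: none
Why: Partial reduction of the ester stops at the tetrahedral aluminium hemiacetal at −78 °C, which releases the aldehyde on work-up; the aldehyde is used fresh so that the α-centre stays intact.

Step 12
Reactants: 12 (4aS,7S,7aR)-1-methoxy-4,7-dimethylhexahydrocyclopenta[c]pyran-3(1H)-one
Product: 19 (4aS,7S,7aR)-1-methoxy-4,7-dimethyl-1,4a,5,6,7,7a-hexahydrocyclopenta[c]pyran-3-yl trifluoromethanesulfonate (epimers at C1), via potassium enolate 18 (not isolated)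
Conditions: KN(SiMe3)2, DMPU, THF, −78 °C; then PhNTf2, −78 °C; cold aq. NH4Cl; used at once
Reagents that add atoms: N-phenylbis(trifluoromethanesulfonimide), O=S(=O)(N(c1ccccc1)S(=O)(=O)C(F)(F)F)C(F)(F)F
Why: Deprotonation at C4, the only position α to the lactone carbonyl, and O-sulfonylation of the enolate give the ketene acetal triflate (lactone enol triflate formation), which makes C4 sp2 and merges the C4 epimers.

Step 13
Reactants: 19 (4aS,7S,7aR)-1-methoxy-4,7-dimethyl-1,4a,5,6,7,7a-hexahydrocyclopenta[c]pyran-3-yl trifluoromethanesulfonate; 17 (2R)-2-[(tert-butyldimethylsilyl)oxy]-3-methylbutanal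
Product: 21 (2R)-2-[(tert-butyldimethylsilyl)oxy]-1-[(4aS,7S,7aR)-1-methoxy-4,7-dimethyl-1,4a,5,6,7,7a-hexahydrocyclopenta[c]pyran-3-yl]-3-methylbutan-1-ol (epimers at C1 and at the carbinol carbon), via alkenylchromium dichloride 20 (not isolated)
Conditions: CrCl2 (6 equiv), NiCl2 (2 mol %), 17 (1.5 equiv), degassed DMF, rt
Reagents that add atoms: none
Why: Zerovalent nickel inserts into the C3–OTf bond, the alkenyl group passes to trivalent chromium and adds chemoselectively to the aldehyde (Nozaki–Hiyama–Kishi coupling, known for lactone-derived ketene acetal triflates); the new carbinol centre need not be controlled because step 14 removes it.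

Step 14
Reactants: 21 (2R)-2-[(tert-butyldimethylsilyl)oxy]-1-[(4aS,7S,7aR)-1-methoxy-4,7-dimethyl-1,4a,5,6,7,7a-hexahydrocyclopenta[c]pyran-3-yl]-3-methylbutan-1-ol
Product: 22 (2R)-2-[(tert-butyldimethylsilyl)oxy]-1-[(4aS,7S,7aR)-1-methoxy-4,7-dimethyl-1,4a,5,6,7,7a-hexahydrocyclopenta[c]pyran-3-yl]-3-methylbutan-1-one (epimers at C1)
Conditions: Dess–Martin periodinane, NaHCO3, CH2Cl2, 0 °C → rt
Reagents that add atoms: none
Why: Buffered Dess–Martin oxidation of the allylic alcohol should give the α-alkoxy enone without touching the acetal or the silyl ether, and it removes the uncontrolled carbinol centre.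

Step 15
Reactants: 22 (2R)-2-[(tert-butyldimethylsilyl)oxy]-1-[(4aS,7S,7aR)-1-methoxy-4,7-dimethyl-1,4a,5,6,7,7a-hexahydrocyclopenta[c]pyran-3-yl]-3-methylbutan-1-one
Product: 23 (2R)-2-hydroxy-1-[(4aS,7S,7aR)-1-methoxy-4,7-dimethyl-1,4a,5,6,7,7a-hexahydrocyclopenta[c]pyran-3-yl]-3-methylbutan-1-one (epimers at C1)
Conditions: Bu4NF, AcOH (1:1), THF, 0 °C → rt
Reagents that add atoms: none
Why: Fluoride cleaves the Si–O bond (desilylation), and buffering with acetic acid keeps the medium non-basic so that the α-hydroxy ketone centre C2' does not enolise.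

Step 16
Reactants: 23 (2R)-2-hydroxy-1-[(4aS,7S,7aR)-1-methoxy-4,7-dimethyl-1,4a,5,6,7,7a-hexahydrocyclopenta[c]pyran-3-yl]-3-methylbutan-1-one
Product: 24 (2R)-1-[(4aS,7S,7aR)-1-methoxy-4,7-dimethyl-1,4a,5,6,7,7a-hexahydrocyclopenta[c]pyran-3-yl]-3-methyl-1-oxobutan-2-yl acetate (epimers at C1)
Conditions: Ac2O, pyridine, DMAP (cat.), CH2Cl2, 0 °C
Reagents that add atoms: acetic anhydride, CC(=O)OC(C)=O
Why: DMAP-catalysed O-acetylation of the secondary alcohol proceeds with retention at C2'.

Step 17
Reactants: 25 2'-hydroxy-6'-methylacetophenone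
Product: 27 4-hydroxy-5-methyl-2H-chromen-2-one, via sodium coumarinolate 26 (not isolated)
Conditions: NaH (3 equiv), (EtO)2CO, toluene, 110 °C; then aq. HCl
Reagents that add atoms: diethyl carbonate, CCOC(=O)OCC
Why: Claisen condensation of the ketone enolate with diethyl carbonate and lactonisation by the phenoxide build the 4-hydroxycoumarin ring; no stereocentre.

Step 18
Reactants: 24 (2R)-1-[(4aS,7S,7aR)-1-methoxy-4,7-dimethyl-1,4a,5,6,7,7a-hexahydrocyclopenta[c]pyran-3-yl]-3-methyl-1-oxobutan-2-yl acetate; 27 4-hydroxy-5-methyl-2H-chromen-2-one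
Product: 28 (2R)-1-[(1R,4aS,7S,7aR)-1-(4-hydroxy-5-methyl-2-oxo-2H-chromen-3-yl)-4,7-dimethyl-1,4a,5,6,7,7a-hexahydrocyclopenta[c]pyran-3-yl]-3-methyl-1-oxobutan-2-yl acetate
Conditions: Sc(OTf)3 (10 mol %), 27 (1.0 equiv), 5 Å MS, MeCN, −20 → 0 °C
Reagents that add atoms: none
Why: Sc(OTf)3 ionises the C1 methoxy group to the ring oxocarbenium ion, which the nucleophilic C3 of the 4-hydroxycoumarin attacks (Friedel–Crafts-type C-alkylation of a vinylogous acid by an acetal, any O-linked adduct re-ionising to the C-linked one); the cyclopentane ring covers the concave face, so attack on the convex face anti to C7 should set C1 as R with the coumarin trans to C7 and pseudo-equatorial, which is also the more stable arrangement.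

Compound list
1 | (S)-citronellal | C[C@H](CC=O)CCC=C(C)C | starting material
2 | (3S)-3,7-dimethyl-2-methylideneoct-6-enal | C[C@H](C(=C)C=O)CCC=C(C)C | intermediate
3 | (5S)-5-methylcyclopent-1-ene-1-carbaldehyde | C[C@H]1CCC=C1C=O | intermediate
4 | triethyl orthopropionate | CCC(OCC)(OCC)OCC | starting material
5 | 1,1-diethoxyprop-1-ene | CC=C(OCC)OCC | intermediate
6 | (4aR,7S)-3,3-diethoxy-4,7-dimethyl-3,4,4a,5,6,7-hexahydrocyclopenta[c]pyran (epimers at C4) | CCOC1(OCC)C(C)[C@H]2CC[C@H](C)C2=CO1 | intermediate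
7 | ethyl 2-[(1R,3S)-2-(hydroxymethylidene)-3-methylcyclopentyl]propanoate | CCOC(=O)C(C)[C@H]1CC[C@H](C)C1=CO | intermediate
8 | ethyl 2-[(1S,2R,3S)-2-formyl-3-methylcyclopentyl]propanoate | CCOC(=O)C(C)[C@H]1CC[C@H](C)[C@H]1C=O | intermediate
9 | ethyl 2-[(1S,2R,3S)-2-(dimethoxymethyl)-3-methylcyclopentyl]propanoate | CCOC(=O)C(C)[C@H]1CC[C@H](C)[C@H]1C(OC)OC | intermediate
10 | lithium 2-[(1S,2R,3S)-2-(dimethoxymethyl)-3-methylcyclopentyl]propanoate | [Li+].[O-]C(=O)C(C)[C@H]1CC[C@H](C)[C@H]1C(OC)OC | intermediate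
11 | 2-[(1S,2R,3S)-2-(dimethoxymethyl)-3-methylcyclopentyl]propanoic acid | OC(=O)C(C)[C@H]1CC[C@H](C)[C@H]1C(OC)OC | intermediate
12 | (4aS,7S,7aR)-1-methoxy-4,7-dimethylhexahydrocyclopenta[c]pyran-3(1H)-one | O=C1C(C)[C@H]2CC[C@H](C)[C@H]2C(OC)O1 | intermediate
13 | (R)-2-hydroxy-3-methylbutanoic acid | CC(C)[C@@H](O)C(=O)O | starting material
14 | methyl (2R)-2-hydroxy-3-methylbutanoate | CC(C)[C@@H](O)C(=O)OC | intermediate
15 | methyl (2R)-2-[(tert-butyldimethylsilyl)oxy]-3-methylbutanoate | CC(C)[C@@H](O[Si](C)(C)C(C)(C)C)C(=O)OC | intermediate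
16 | [(2R)-2-[(tert-butyldimethylsilyl)oxy]-1-methoxy-3-methylbutoxy]bis(2-methylpropyl)aluminium | CC(C)[C@@H](O[Si](C)(C)C(C)(C)C)C(OC)O[Al](CC(C)C)CC(C)C | intermediate
17 | (2R)-2-[(tert-butyldimethylsilyl)oxy]-3-methylbutanal | CC(C)[C@@H](O[Si](C)(C)C(C)(C)C)C=O | intermediate
18 | potassium (4aS,7S,7aR)-1-methoxy-4,7-dimethyl-1,4a,5,6,7,7a-hexahydrocyclopenta[c]pyran-3-olate | [K+].[O-]C1=C(C)[C@H]2CC[C@H](C)[C@H]2C(OC)O1 | intermediate
19 | (4aS,7S,7aR)-1-methoxy-4,7-dimethyl-1,4a,5,6,7,7a-hexahydrocyclopenta[c]pyran-3-yl trifluoromethanesulfonate | O=S(=O)(OC1=C(C)[C@H]2CC[C@H](C)[C@H]2C(OC)O1)C(F)(F)F | intermediate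
20 | dichloro[(4aS,7S,7aR)-1-methoxy-4,7-dimethyl-1,4a,5,6,7,7a-hexahydrocyclopenta[c]pyran-3-yl]chromium | Cl[Cr](Cl)C1=C(C)[C@H]2CC[C@H](C)[C@H]2C(OC)O1 | intermediate
21 | (2R)-2-[(tert-butyldimethylsilyl)oxy]-1-[(4aS,7S,7aR)-1-methoxy-4,7-dimethyl-1,4a,5,6,7,7a-hexahydrocyclopenta[c]pyran-3-yl]-3-methylbutan-1-ol | CC(C)[C@@H](O[Si](C)(C)C(C)(C)C)C(O)C1=C(C)[C@H]2CC[C@H](C)[C@H]2C(OC)O1 | intermediate
22 | (2R)-2-[(tert-butyldimethylsilyl)oxy]-1-[(4aS,7S,7aR)-1-methoxy-4,7-dimethyl-1,4a,5,6,7,7a-hexahydrocyclopenta[c]pyran-3-yl]-3-methylbutan-1-one | CC(C)[C@@H](O[Si](C)(C)C(C)(C)C)C(=O)C1=C(C)[C@H]2CC[C@H](C)[C@H]2C(OC)O1 | intermediate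
23 | (2R)-2-hydroxy-1-[(4aS,7S,7aR)-1-methoxy-4,7-dimethyl-1,4a,5,6,7,7a-hexahydrocyclopenta[c]pyran-3-yl]-3-methylbutan-1-one | CC(C)[C@@H](O)C(=O)C1=C(C)[C@H]2CC[C@H](C)[C@H]2C(OC)O1 | intermediate
24 | (2R)-1-[(4aS,7S,7aR)-1-methoxy-4,7-dimethyl-1,4a,5,6,7,7a-hexahydrocyclopenta[c]pyran-3-yl]-3-methyl-1-oxobutan-2-yl acetate | CC(C)[C@@H](OC(C)=O)C(=O)C1=C(C)[C@H]2CC[C@H](C)[C@H]2C(OC)O1 | intermediate
25 | 2'-hydroxy-6'-methylacetophenone | CC(=O)c1c(C)cccc1O | starting material
26 | sodium 5-methyl-2-oxo-2H-chromen-4-olate | [Na+].[O-]c1cc(=O)oc2cccc(C)c12 | intermediate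
27 | 4-hydroxy-5-methyl-2H-chromen-2-one | Cc1cccc2oc(=O)cc(O)c12 | intermediate
28 | (2R)-1-[(1R,4aS,7S,7aR)-1-(4-hydroxy-5-methyl-2-oxo-2H-chromen-3-yl)-4,7-dimethyl-1,4a,5,6,7,7a-hexahydrocyclopenta[c]pyran-3-yl]-3-methyl-1-oxobutan-2-yl acetate | CC(=O)O[C@@H](C(=O)C1=C(C)[C@H]2CC[C@H](C)[C@H]2[C@H](c2c(O)c3c(C)cccc3oc2=O)O1)C(C)C | target

Total step count: 18 steps.
Longest linear sequence: 13 steps (steps 1, 2, 4 to 8, 12 to 16 and 18, from compound 1).

Steps most likely to fail

Step 4 (key step). What may go wrong: Lewis-acid-induced oligomerisation or hydrolysis of the ketene acetal, or an uncatalysed background cycloaddition that bypasses the catalyst and leaves poor facial selectivity at C4a. The fallback uses known reactions only, sets out from 3 and comes back at 8. Luche reduction of 3 (NaBH4, CeCl3·7H2O, MeOH, 0 °C) gives [(5S)-5-methylcyclopent-1-en-1-yl]methanol F1. Johnson–Claisen rearrangement of this alcohol with 4 (EtCO2H cat., 140 °C) forms the C4–C4a bond by a [3,3] shift and gives ethyl 2-[(1R,3S)-3-methyl-2-methylidenecyclopentyl]propanoate F2; here the C7 methyl alone steers the new bond anti, so the C4a epimer would have to be removed by chromatography. Hydroboration with 9-BBN on the face away from the C4a branch, followed by oxidation with NaBO3·4H2O, should give ethyl 2-[(1S,2R,3S)-2-(hydroxymethyl)-3-methylcyclopentyl]propanoate F3, and Dess–Martin oxidation then returns to 8.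

Step 13. What may go wrong: hydrolytic loss of the triflate group and slow oxidative addition at the tetrasubstituted ketene acetal carbon, so that reduction of the triflate outruns carbon–carbon bond formation. The fallback sets out from 12 and comes back at 21. KN(SiMe3)2 and (PhO)2P(O)Cl in THF at −78 °C give the more robust ketene acetal phosphate, (4aS,7S,7aR)-1-methoxy-4,7-dimethyl-1,4a,5,6,7,7a-hexahydrocyclopenta[c]pyran-3-yl diphenyl phosphate F4. Pd(PPh3)4, (Me3Sn)2 and LiCl in THF convert it into trimethyl[(4aS,7S,7aR)-1-methoxy-4,7-dimethyl-1,4a,5,6,7,7a-hexahydrocyclopenta[c]pyran-3-yl]stannane F5. Tin–lithium exchange with MeLi at −78 °C gives [(4aS,7S,7aR)-1-methoxy-4,7-dimethyl-1,4a,5,6,7,7a-hexahydrocyclopenta[c]pyran-3-yl]lithium F6, which adds to aldehyde 17 to give 21.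

Step 18. What may go wrong: reversible ionisation of the C1–O2 bond of the product under the protic Lewis-acid conditions, which lets a second coumarin add at C1 and erodes the C1 selectivity, together with competing O-alkylation of the 4-hydroxyl group. The fallback sets out from 27 and comes back at 28. Silylation of 27 with (Me3Si)2NH gives 5-methyl-4-[(trimethylsilyl)oxy]-2H-chromen-2-one F7. This silyl enol ether is combined with 24 (1:1) and catalytic Me3SiOTf in CH2Cl2 at −78 °C in a Mukaiyama-type substitution of the acetal. The carbon–carbon bond then forms irreversibly under aprotic conditions, and aqueous work-up should deliver 28.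

Further compounds
F1 | step 4 | [(5S)-5-methylcyclopent-1-en-1-yl]methanol | C[C@H]1CCC=C1CO
F2 | step 4 | ethyl 2-[(1R,3S)-3-methyl-2-methylidenecyclopentyl]propanoate | CCOC(=O)C(C)[C@H]1CC[C@H](C)C1=C
F3 | step 4 | ethyl 2-[(1S,2R,3S)-2-(hydroxymethyl)-3-methylcyclopentyl]propanoate | CCOC(=O)C(C)[C@H]1CC[C@H](C)[C@H]1CO
F4 | step 13 | (4aS,7S,7aR)-1-methoxy-4,7-dimethyl-1,4a,5,6,7,7a-hexahydrocyclopenta[c]pyran-3-yl diphenyl phosphate | O=P(Oc1ccccc1)(Oc1ccccc1)OC1=C(C)[C@H]2CC[C@H](C)[C@H]2C(OC)O1
F5 | step 13 | trimethyl[(4aS,7S,7aR)-1-methoxy-4,7-dimethyl-1,4a,5,6,7,7a-hexahydrocyclopenta[c]pyran-3-yl]stannane | C[Sn](C)(C)C1=C(C)[C@H]2CC[C@H](C)[C@H]2C(OC)O1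
F6 | step 13 | [(4aS,7S,7aR)-1-methoxy-4,7-dimethyl-1,4a,5,6,7,7a-hexahydrocyclopenta[c]pyran-3-yl]lithium | [Li]C1=C(C)[C@H]2CC[C@H](C)[C@H]2C(OC)O1
F7 | step 18 | 5-methyl-4-[(trimethylsilyl)oxy]-2H-chromen-2-one | Cc1cccc2oc(=O)cc(O[Si](C)(C)C)c12
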